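With carbons numbered as in the target SMILES, the homoallylic pair C5–O/C1=CH2 on the norbornane core marks an opened cyclopropylcarbinyl cation, so the target is traced to a nortricyclene holding a C1–C5–C6 cyclopropane. The key step builds that cage in one operation: a C5 diazoalkane, released from the tosylhydrazone of a cis-fused hexahydroindene (acetaldehyde arm on C3, silyloxymethyl on C1), adds across the C1=C6 alkene, forming C1–C5 and C5–C6, closing the cyclopropane and the C3–C4–C5–C6–C7 ring and fixing C1, C5 and C6. Solvolysis then reopens C1–C5 with exo water at C5, and a malonate–Knoevenagel sequence adds the caffeate.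

Key step: step 10

Remark: C1–C11 are the ring carbons in target-SMILES order (C1 methylidene-bearing, C2 CH2, C3 quaternary bridgehead, C4 CH2, C5 carbinol, C6 bridgehead CH, C7 methyl-bearing bridge, C8–C10 CH2, C11 gem-dimethyl); all reagents named are taken as commercial; enolates, alkoxides, the hydrazone anion and short-lived carbenes, diradicals and cations are stages within a step and are named in the Why lines without numbers.

Step 1
Reactants: 1 β-homocyclocitral
Product: 2 β-homocyclocitral dimethyl acetal
Conditions: HC(OMe)3, PPTS (cat.), MeOH, rt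
Reagents that add atoms: trimethyl orthoformate, COC(OC)OC; methanol, CO
Why: Acid-catalysed acetalisation with the orthoformate as dehydrating agent masks the aldehyde for the oxidation, organolithium and carbene steps, and the tetrasubstituted β,γ-alkene has no reason to migrate under these mild conditions.

Step 2
Reactants: 2 β-homocyclocitral dimethyl acetal
Product: 3 3-(2,2-dimethoxyethyl)-2,4,4-trimethylcyclohex-2-en-1-one
Conditions: t-BuOOH, Rh2(cap)4 (1 mol %), K2CO3, CH2Cl2, rt
Reagents that add atoms: tert-butyl hydroperoxide, CC(C)(C)OO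
Why: Radical allylic C–H oxidation (tert-butylperoxyl chain) should attack C8, the only ring methylene next to the tetrasubstituted alkene, because the side-chain CH2 is shielded by the gem-dimethyl carbon and deactivated by two β-oxygens and the methyl group is primary, as in the ring oxidation of β-ionone-type cyclohexenes.

Step 3
Reactants: 3 3-(2,2-dimethoxyethyl)-2,4,4-trimethylcyclohex-2-en-1-one
Product: 4 (1R)-3-(2,2-dimethoxyethyl)-2,4,4-trimethylcyclohex-2-en-1-ol
Conditions: (S)-2-methyl-CBS-oxazaborolidine (10 mol %), BH3·SMe2, THF, −20 °C; MeOH quench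
Reagents that add atoms: none
Why: Corey–Bakshi–Shibata reduction in which the α-methylated alkene flank acts as the large substituent, so the (S)-oxazaborolidine–borane complex should deliver hydride to one carbonyl face and set C8 as R with 1,2-selectivity.

Step 4
Reactants: 4 (1R)-3-(2,2-dimethoxyethyl)-2,4,4-trimethylcyclohex-2-en-1-ol; 5 N,N-dimethylacetamide dimethyl acetal
Product: 7 2-[(1S)-1-(2,2-dimethoxyethyl)-2,6,6-trimethylcyclohex-2-en-1-yl]-N,N-dimethylacetamide, via ketene N,O-acetal 6 (not isolated)
Conditions: xylene, 140 °C, MeOH distilled off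
Reagents that add atoms: N,N-dimethylacetamide dimethyl acetal 5, CN(C)C(C)(OC)OC
Why: Eschenmoser–Claisen rearrangement, in which alcohol exchange gives the ketene N,O-acetal and its suprafacial [3,3] shift through the ring-constrained boat transition state transfers the C8 configuration to the quaternary C3 by placing the acetamide arm on the face that carried oxygen, under neutral conditions that the dimethyl acetal tolerates.

Step 5
Reactants: 7 2-[(1S)-1-(2,2-dimethoxyethyl)-2,6,6-trimethylcyclohex-2-en-1-yl]-N,N-dimethylacetamide
Product: 8 2-[(1R,2S)-1-(2,2-dimethoxyethyl)-2,6,6-trimethylcyclohexyl]-N,N-dimethylacetamide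
Conditions: H2 (1 atm), [Ir(cod)(PCy3)(py)]PF6 (5 mol %), dry CH2Cl2, rt
Reagents that add atoms: none
Why: Amide-directed homogeneous hydrogenation, in which the amide carbonyl binds the cationic iridium centre far more strongly than the acetal ethers and delivers both hydrogens to the alkene face syn to the acetamide arm, setting C7 with its hydrogen cis to that arm and its methyl cis to the acetal arm.

Step 6
Reactants: 8 2-[(1R,2S)-1-(2,2-dimethoxyethyl)-2,6,6-trimethylcyclohexyl]-N,N-dimethylacetamide
Product: 9 1-[(1R,2S)-1-(2,2-dimethoxyethyl)-2,6,6-trimethylcyclohexyl]propan-2-one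
Conditions: MeLi, THF, −78 → 0 °C; H2O
Reagents that add atoms: methyllithium, [Li]C
Why: Addition of an organolithium to a tertiary amide stops at the lithium hemiaminal alkoxide, which releases the methyl ketone only on aqueous work-up, so no tertiary alcohol should form.

Step 7
Reactants: 9 1-[(1R,2S)-1-(2,2-dimethoxyethyl)-2,6,6-trimethylcyclohexyl]propan-2-one
Product: 11 1-[(tert-butyldimethylsilyl)oxy]-3-[(1R,2S)-1-(2,2-dimethoxyethyl)-2,6,6-trimethylcyclohexyl]propan-2-one, via TBS enol ether 10 (not isolated)
Conditions: LiN(i-Pr)2, THF, −78 °C; TBSCl, DMPU, −78 → 0 °C; then mCPBA, NaHCO3, CH2Cl2, 0 °C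
Reagents that add atoms: tert-butyldimethylsilyl chloride, CC(C)(C)[Si](C)(C)Cl; mCPBA, OOC(=O)c1cccc(Cl)c1
Why: Kinetic enolisation takes the methyl protons because the other α-carbon is neopentylic, O-silylation gives the terminal silyl enol ether, and Rubottom oxidation (epoxidation followed by 1,4-silyl shift) should deliver the α-silyloxy ketone with the silyl group retained.

Step 8
Reactants: 11 1-[(tert-butyldimethylsilyl)oxy]-3-[(1R,2S)-1-(2,2-dimethoxyethyl)-2,6,6-trimethylcyclohexyl]propan-2-one
Product: 13 tert-butyl{[(3aS,7aR)-7a-(2,2-dimethoxyethyl)-3a,7,7-trimethyl-3a,4,5,6,7,7a-hexahydro-1H-inden-2-yl]methoxy}dimethylsilane, via diazoalkene 12 (not isolated)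
Conditions: TMSCHN2, n-BuLi, THF, −78 °C → rt
Reagents that add atoms: (trimethylsilyl)diazomethane, C[Si](C)(C)C=[N+]=[N-]
Why: Lithiated trimethylsilyldiazomethane adds to the ketone, Peterson-type loss of LiOSiMe3 gives the diazoalkene, and the alkylidene carbene formed on N2 loss undergoes 1,5 C–H insertion into the tertiary C7–H bond with retention (that hydrogen is cis to the carbene arm), so the cis-fused cyclopentene and the quaternary C7 arise together, while the only other 1,5 C–H bonds (at C4) are secondary and deactivated by the β-acetal oxygens and the silyl ether offers no C–H on its 1,5 atom.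

Step 9
Reactants: 13 tert-butyl{[(3aS,7aR)-7a-(2,2-dimethoxyethyl)-3a,7,7-trimethyl-3a,4,5,6,7,7a-hexahydro-1H-inden-2-yl]methoxy}dimethylsilane; 14 p-toluenesulfonyl hydrazide
Product: 16 tosylhydrazone of the cis-fused cyclopentene aldehyde, via aldehyde 15 (not isolated)
Conditions: PPTS (cat.), acetone/H2O (10:1), 45 °C; concentrate; then TsNHNH2, MeOH, rt
Reagents that add atoms: p-toluenesulfonyl hydrazide 14, Cc1ccc(cc1)S(=O)(=O)NN
Why: Buffered acid hydrolysis cleaves the dimethyl acetal without touching the primary silyl ether, and the unhindered aldehyde then condenses with the hydrazide to the tosylhydrazone.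

Step 10
Reactants: 16 tosylhydrazone of the cis-fused cyclopentene aldehyde
Product: 19 tetracyclic nortricyclene silyl ether, via diazoalkane 17 (not isolated), via pyrazoline 18 (not isolated)
Conditions: NaH, THF, 0 °C; then diglyme, 110 → 140 °C, 0.01 M
Reagents that add atoms: none
Why: NaH gives the hydrazone anion, which on heating loses p-toluenesulfinate (aprotic Bamford–Stevens conditions) to release the C5 diazoalkane; this adds as a 1,3-dipole across C1=C6 (C5 to C6, terminal N to C1), and the strained 1-pyrazoline extrudes N2 to a C1/C5 1,3-diradical that can only recombine, since a hydrogen shift would need a bridgehead alkene. The closest known reaction type is the intramolecular cyclopropanation of alkenyl aldehyde tosylhydrazones through their diazoalkanes, here on a cyclopent-3-enylacetaldehyde framework that leads to a nortricyclene. The C3–C4–C5–C6–C7 ring closes in a 5-exo sense during the cycloaddition (bond C5–C6), and the cyclopropane closes by 3-exo radical recombination (bond C1–C5), which also completes the C1–C2–C3–C4–C5 ring. C1, C5 and C6 are controlled by the cis ring fusion built in steps 4, 5 and 8: the C4–C5 arm on C3 reaches only the alkene face syn to it, and the cage admits one configuration. The step needs cycloaddition to outrun both N2 loss to the free carbene (whose 1,2-hydride shift would give a vinyl group) and azine formation; the cis fusion, buttressed by the gem-dimethyl group, holds C5 over the alkene, and high dilution with a moderate temperature should suppress the carbene and bimolecular paths.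

Step 11
Reactants: 19 tetracyclic nortricyclene silyl ether
Product: 20 nortricyclene cyclopropylcarbinol (CH2OH on C1)
Conditions: Bu4NF, THF, 0 °C → rt
Reagents that add atoms: none
Why: Fluoride-induced desilylation is selective for the Si–O bond and leaves the hydrocarbon cage, which carries no other functional group, untouched.

Step 12
Reactants: 20 nortricyclene cyclopropylcarbinol
Product: 22 exo-C5 homoallylic alcohol with the C1 methylidene, via mesylate 21 (not isolated)
Conditions: Ms2O, Et3N, CH2Cl2, −20 °C; then acetone/H2O (2:1), NaHCO3, 25–40 °C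
Reagents that add atoms: water, O; methanesulfonic anhydride, CS(=O)(=O)OS(C)(=O)=O (its atoms stay in 21 only)
Why: Cyclopropylcarbinyl–homoallyl rearrangement under buffered SN1 solvolysis, in which the primary mesylate ionises with participation of the C1–C5 bond and water should enter the delocalised cation at C5 anti to that bond (the exo face) and not at C6, whose backside is blocked by the C7 methyl, so the C5 carbinol is set exo (R) by inversion while cleavage of C1–C5 leaves the methylidene, and capture at the carbinyl carbon merely returns 20 for recycling.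

Step 13
Reactants: 22 exo-C5 homoallylic alcohol; 23 Meldrum's acid
Product: 24 hydrogen malonate of alcohol 22
Conditions: toluene, 100 °C
Reagents that add atoms: Meldrum's acid 23, CC1(C)OC(=O)CC(=O)O1
Why: Ring-opening acylation of the alcohol by thermolysed Meldrum's acid with loss of acetone gives the malonic half-ester, a reaction that works for hindered secondary alcohols and disturbs neither the C5 configuration nor the exocyclic alkene.

Step 14
Reactants: 24 hydrogen malonate of alcohol 22; 25 3,4-dihydroxybenzaldehyde
Product: 26 CNP0308742.2 (target)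
Conditions: pyridine, piperidine (cat.), 45 °C, argon
Reagents that add atoms: 3,4-dihydroxybenzaldehyde 25, O=Cc1ccc(O)c(O)c1
Why: Knoevenagel–Doebner condensation, in which the piperidine-derived iminium of the aldehyde condenses with the malonate half-ester and decarboxylative elimination gives the (E)-cinnamate directly, so the catechol needs no protection and the secondary ester is never exposed to hydrolytic conditions.

Compound list
1 | β-homocyclocitral, 2-(2,6,6-trimethylcyclohex-1-en-1-yl)acetaldehyde | O=CCC1=C(C)CCCC1(C)C | starting material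
2 | 2-(2,2-dimethoxyethyl)-1,3,3-trimethylcyclohex-1-ene (β-homocyclocitral dimethyl acetal) | COC(OC)CC1=C(C)CCCC1(C)C | intermediate
3 | 3-(2,2-dimethoxyethyl)-2,4,4-trimethylcyclohex-2-en-1-one | COC(OC)CC1=C(C)C(=O)CCC1(C)C | intermediate
4 | (1R)-3-(2,2-dimethoxyethyl)-2,4,4-trimethylcyclohex-2-en-1-ol | O[C@@H]1CCC(C)(C)C(CC(OC)OC)=C1C | intermediate
5 | N,N-dimethylacetamide dimethyl acetal | CN(C)C(C)(OC)OC | starting material
6 | ketene N,O-acetal of 4, N,N-dimethyl-1-{[(1R)-3-(2,2-dimethoxyethyl)-2,4,4-trimethylcyclohex-2-en-1-yl]oxy}ethenamine (formed in the flask) | C=C(N(C)C)O[C@@H]1CCC(C)(C)C(CC(OC)OC)=C1C | intermediate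
7 | 2-[(1S)-1-(2,2-dimethoxyethyl)-2,6,6-trimethylcyclohex-2-en-1-yl]-N,N-dimethylacetamide | CN(C)C(=O)C[C@]1(CC(OC)OC)C(C)=CCCC1(C)C | intermediate
8 | 2-[(1R,2S)-1-(2,2-dimethoxyethyl)-2,6,6-trimethylcyclohexyl]-N,N-dimethylacetamide (ring C7 hydrogen cis to the acetamide arm) | CN(C)C(=O)C[C@]1(CC(OC)OC)[C@@H](C)CCCC1(C)C | intermediate
9 | 1-[(1R,2S)-1-(2,2-dimethoxyethyl)-2,6,6-trimethylcyclohexyl]propan-2-one | CC(=O)C[C@]1(CC(OC)OC)[C@@H](C)CCCC1(C)C | intermediate
10 | tert-butyl({3-[(1S,2S)-1-(2,2-dimethoxyethyl)-2,6,6-trimethylcyclohexyl]prop-1-en-2-yl}oxy)dimethylsilane (TBS enol ether, formed in the flask) | C=C(O[Si](C)(C)C(C)(C)C)C[C@]1(CC(OC)OC)[C@@H](C)CCCC1(C)C | intermediate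
11 | 1-[(tert-butyldimethylsilyl)oxy]-3-[(1R,2S)-1-(2,2-dimethoxyethyl)-2,6,6-trimethylcyclohexyl]propan-2-one | CC(C)(C)[Si](C)(C)OCC(=O)C[C@]1(CC(OC)OC)[C@@H](C)CCCC1(C)C | intermediate
12 | 1-diazoalkene from 11, carbonyl oxygen replaced by =C=N2, (1S,2S) ring configuration (formed in the flask) | [N-]=[N+]=C=C(CO[Si](C)(C)C(C)(C)C)C[C@]1(CC(OC)OC)[C@@H](C)CCCC1(C)C | intermediate
13 | tert-butyl{[(3aS,7aR)-7a-(2,2-dimethoxyethyl)-3a,7,7-trimethyl-3a,4,5,6,7,7a-hexahydro-1H-inden-2-yl]methoxy}dimethylsilane (cis-fused) | CC(C)(C)[Si](C)(C)OCC1=C[C@]2(C)CCCC(C)(C)[C@]2(CC(OC)OC)C1 | intermediate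
14 | p-toluenesulfonyl hydrazide | Cc1ccc(cc1)S(=O)(=O)NN | starting material
15 | 2-[(3aS,7aR)-2-{[(tert-butyldimethylsilyl)oxy]methyl}-3a,7,7-trimethyl-3a,4,5,6,7,7a-hexahydro-1H-inden-7a-yl]acetaldehyde (formed in the flask) | CC(C)(C)[Si](C)(C)OCC1=C[C@]2(C)CCCC(C)(C)[C@]2(CC=O)C1 | intermediate
16 | (E)-p-toluenesulfonylhydrazone of aldehyde 15, (3aS,7aR) | CC(C)(C)[Si](C)(C)OCC1=C[C@]2(C)CCCC(C)(C)[C@]2(C/C=N/NS(=O)(=O)c3ccc(C)cc3)C1 | intermediate
17 | diazoalkane from 16, CH2–CH=N2 arm on C3, (3aS,7aR) (formed in the flask) | CC(C)(C)[Si](C)(C)OCC1=C[C@]2(C)CCCC(C)(C)[C@]2(CC=[N+]=[N-])C1 | intermediate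
18 | tetracyclic 1-pyrazoline, N=N bridging C5 and C1 on the endo side, C5–C6 bonded, CH2OTBS on C1 (formed in the flask) | CC(C)(C)[Si](C)(C)OC[C@@]14C[C@]23C[C@H](N=N4)[C@H]1[C@]2(C)CCCC3(C)C | intermediate
19 | tetracyclic nortricyclene silyl ether: C1–C5–C6 cyclopropane, C3 apex, fused at C3–C7 to the gem-dimethylcyclohexane, CH2OTBS on C1, methyl on C7, cage configuration as in the SMILES | CC(C)(C)[Si](C)(C)OC[C@@]14C[C@]23C[C@H]4[C@H]1[C@]2(C)CCCC3(C)C | intermediate
20 | nortricyclene cyclopropylcarbinol, CH2OH on C1, cage as in 19 | OC[C@@]14C[C@]23C[C@H]4[C@H]1[C@]2(C)CCCC3(C)C | intermediate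
21 | methanesulfonate of 20 (formed in the flask) | CS(=O)(=O)OC[C@@]14C[C@]23C[C@H]4[C@H]1[C@]2(C)CCCC3(C)C | intermediate
22 | (3R,5R,6R,7S) exo-C5 alcohol of the methylidene norbornane core (hydroxyl syn to the C7 bridge, methylidene on C1) | C=C1C[C@]23C[C@@H](O)[C@H]1[C@]2(C)CCCC3(C)C | intermediate
23 | Meldrum's acid, 2,2-dimethyl-1,3-dioxane-4,6-dione | CC1(C)OC(=O)CC(=O)O1 | starting material
24 | hydrogen malonate (3-oxo-3-alkoxypropanoic acid) of alcohol 22 | C=C1C[C@]23C[C@@H](OC(=O)CC(=O)O)[C@H]1[C@]2(C)CCCC3(C)C | intermediate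
25 | 3,4-dihydroxybenzaldehyde | O=Cc1ccc(O)c(O)c1 | starting material
26 | CNP0308742.2, (E)-caffeate of alcohol 22, (3R,5R,6R,7S) in the stated numbering | C=C1C[C@]23C[C@@H](OC(=O)/C=C/c4ccc(O)c(O)c4)[C@H]1[C@]2(C)CCCC3(C)C | target

Total step count: 14. Longest linear sequence: 14 steps (1 to 26).

Steps most likely to fail

Step 10. The diazoalkane may lose N2 before it cycloadds, after which the free carbene would undergo 1,2-hydride shift to a vinyl group, or two diazo molecules may couple to an azine. The fallback replaces the free diazoalkane by a zinc carbenoid. It sets out from aldehyde 15, isolated after the hydrolysis stage of step 9. N2H4·H2O in EtOH should give the N-unsubstituted hydrazone F1, and I2 with Et3N in THF should convert it into the 1,1-diiodide F2 (the known hydrazone-to-gem-diiodide iodination). Et2Zn in CH2Cl2 at 0 °C should then turn F2 into an α-iodoalkylzinc carbenoid that cyclopropanates C1=C6 intramolecularly (intramolecular Simmons–Smith reaction, assisted by the allylic silyl ether oxygen). The fallback comes back to the route at 19.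

Step 12. The delocalised cation may be captured at C5 without facial control, or lose that control through ion-pair return, so that the endo epimer forms beside 22. The fallback sets the C5 configuration by hydride delivery instead of by the solvolysis. It sets out from 20, and ionisation as in step 12 is used only to open the ring. The crude homoallylic alcohols, 22 together with its endo epimer F3, are oxidised with Dess–Martin periodinane to the β,γ-unsaturated ketone F4, whose bridgehead α-position cannot enolise. LiAlH4 in THF at −78 °C should then attack from the endo face, because the C7 methyl shields the exo face as the syn methyl does in camphor. The fallback comes back to the route at 22.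

Step 4. At the crowded C3, flanked by the gem-dimethyl carbon, thermal elimination of the ketene N,O-acetal to a diene may outrun the rearrangement. The fallback is an Ireland–Claisen rearrangement through an ester enolate at low temperature. It sets out from 4. Ac2O with DMAP and pyridine gives the allylic acetate F5, and LiN(i-Pr)2 with TMSCl in THF at −78 °C gives the ketene silyl acetal F6. F6 should rearrange below 60 °C, with the same suprafacial transfer, to the trimethylsilyl ester F7, and mild aqueous work-up gives the acid F8. Coupling with Me2NH (EDC, HOBt, CH2Cl2) comes back to the route at 7.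

Further compounds
F1 | step 10 | hydrazone of aldehyde 15 | CC(C)(C)[Si](C)(C)OCC1=C[C@]2(C)CCCC(C)(C)[C@]2(CC=NN)C1
F2 | step 10 | 1,1-diiodide, CH2–CHI2 arm on C3 | CC(C)(C)[Si](C)(C)OCC1=C[C@]2(C)CCCC(C)(C)[C@]2(CC(I)I)C1
F3 | step 12 | endo-C5 epimer of alcohol 22 | C=C1C[C@]23C[C@H](O)[C@H]1[C@]2(C)CCCC3(C)C
F4 | step 12 | C5 ketone of the methylidene norbornane core | C=C1C[C@]23CC(=O)[C@H]1[C@]2(C)CCCC3(C)C
F5 | step 4 | acetate of allylic alcohol 4 | CC(=O)O[C@@H]1CCC(C)(C)C(CC(OC)OC)=C1C
F6 | step 4 | ketene trimethylsilyl acetal of F5 | C=C(O[Si](C)(C)C)O[C@@H]1CCC(C)(C)C(CC(OC)OC)=C1C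
F7 | step 4 | trimethylsilyl 2-[(1S)-1-(2,2-dimethoxyethyl)-2,6,6-trimethylcyclohex-2-en-1-yl]acetate | C[Si](C)(C)OC(=O)C[C@]1(CC(OC)OC)C(C)=CCCC1(C)C
F8 | step 4 | 2-[(1S)-1-(2,2-dimethoxyethyl)-2,6,6-trimethylcyclohex-2-en-1-yl]acetic acid | OC(=O)C[C@]1(CC(OC)OC)C(C)=CCCC1(C)C
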